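(The numbers in the tables are simulated with made-up constants.)

Decide first to rank these flasks by how the coupling partner's charge compares with the substrate's, and leave rates aside.

| flask | substrate | coupling partner | remark | time |
|---|---|---|---|---|
| winter | 1.5 M | 1.4 M | run made earlier |  |
| autumn | 1.1 M | 3 M | run made earlier |  |
| Wednesday's | 1.5 M | 2.00 M |  | 8.0 d |
| Sunday's | 3.0 M | 1.00 M |  | 8.0 d |
| Tuesday's | 2.5 M | 1.00 M |  | 8.0 d |
| Friday's | 1.5 M | 1.00 M |  | 8.0 d |
| Thursday's | 1.5 M | 3.00 M |  | 8.0 d |
| Saturday's | 0.40 M | 2.00 M |  | 8.0 d |

| run | time / d | product / % | substrate / % |
|---|---|---|---|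
| winter | 0.625 | 28.6 | 71.0 |
| winter | 1.25 | 39.1 | 61.6 |
| winter | 1.67 | 42.0 | 58.7 |
| winter | 2.50 | 45.7 | 53.7 |
| winter | 3.00 | 48.0 | 52.8 |
| winter | 4.00 | 48.7 | 51.4 |
| autumn | 0.833 | 50.5 | 48.9 |
| autumn | 1.67 | 61.1 | 39.9 |
| autumn | 2.50 | 66.7 | 33.9 |
| autumn | 3.00 | 68.3 | 31.2 |
| autumn | 4.00 | 71.2 | 28.8 |

(scatter of a reading: 0.5 percentage points)

- the analysis behind the earlier runs scatters by 0.5 percentage points, standard deviation

1. the flasks put in order of amount of product, in percent of the substrate charged, best first, at 8.0 d (Wednesday's / Sunday's / Tuesday's / Friday's / Thursday's / Saturday's)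
2. the amount of product, in percent of the substrate charged of the flask you put first, at 8.0 d
3. the amount of product, in percent of the substrate charged of the flask you put last, at 8.0 d

Start with the main step by itself: substrate and coupling partner give product one for one. In the winter run the coupling partner is the limiting reagent, so the product could reach 93.3% of the substrate. The readings level at 48.7% by 4.00 d, about half of that, while substrate and product still add to 100%.

So add a second process that holds the coupling partner back from the substrate, without yet saying what it is. Then try a rule that takes the level as reached. For Sunday's, 25.0% is f, the coupling partner's share of the two charges, that is partner divided by substrate plus partner, and you read f as the percent of substrate ending as product. The winter run has f at 48.3%, close to its level. The autumn run has 73.2% against 71.2% at 4.00 d, and it is still climbing.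

Time comes last. The autumn run gained 2.9 percentage points over its final interval, so you expect Saturday's to end somewhat under its f of 83.3%. Ranked by f, the flasks run from Saturday's down through Thursday's, Wednesday's, Friday's and Tuesday's to Sunday's at 25.0%.

The forecast has the same order, Saturday's > Thursday's > Wednesday's > Friday's > Tuesday's > Sunday's, with 82% on top and 25.5% last, slightly different numbers from f. Its ground is that the levelling points to “a reversible reaction rather than a stall”.

The flasks give Saturday's > Thursday's > Wednesday's > Friday's > Tuesday's > Sunday's, with 78.4% and 26.1%.

    substrate + coupling partner → product + released group (k = 0.0270 M⁻¹ h⁻¹)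
    2 coupling partner → homo dimer (k = 0.0220 M⁻¹ h⁻¹)

Sunday's product stops at 26.1% because the coupling partner wears away: with it held at its charge, product would reach 99.4%, and 0% of its charge is left at 8.00 d, with f at 25.0%. Saturday's, with 4.0% of its own charge of coupling partner left at 8.00 d, stands below its f of 83.3%, and a run of Saturday's stopped at 4.91 d would read 5 points lower, further from the forecast's 82%. The same flask as Sunday's with 0.25 M of coupling partner has f at 7.69% and gives 7.80%.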